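**Plan**

Numbering: ring A (ten-membered carbocycle) is C1=C2 (E), C3H2, C4(=C15H2), C5(OAc), C6, C7, C8(OTig), C9H2, C10(CH3)(OH); ring B (α-methylene γ-lactone) is O–C12(=O)–C11(=C13H2), fused to ring A at C6 (oxygen) and C7.
Feature and cuts: C5 of ring A is an allylic carbinol flanked by the exocyclic C4=C15 methylene and by the oxygenated C6 of ring B, which is the retron of a 2-iodoalkene adding to an aldehyde. After removal of the C5 acetate, ring A is cut at C4–C5, then at C1=C2 (olefination), at C7–C8 together with C11–C13 (conjugate addition with iminium capture) and at C8–C9 (dithiane–epoxide opening).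
Forward: ring B is present from the start as a silylated butenolide. The C8–C10–C1 dithiane adds to it, the C1 aldehyde is joined to an iodobutenyl sulfone to complete the chain C8 to C15, the C8 ketone is unmasked, reduced and tigloylated, and ring A closes last at C4–C5.
Stereochemistry: C6 comes from the butenolide and C10 from the glycidol. C7 is set by addition anti to the C6 side chain, C8 by oxazaborolidine-controlled ketone reduction, the C1=C2 geometry by the Julia–Kocienski reaction, and C5 in the ring closure under control of C6.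

Key step: step 16

Remark: (S)-2-methylglycidol (also the product of asymmetric epoxidation of methallyl alcohol), 1,3-dithiane, (S)-5-(hydroxymethyl)furan-2(5H)-one and but-3-yn-1-ol are taken as the commercial starting materials, so C10 and C6 are bought, not made.

**Route**

Step 1
Reactants: 1 (S)-2-methylglycidol
Product: 2 (R)-triethyl[(2-methyloxiran-2-yl)methoxy]silane
Conditions: Et3SiCl, imidazole, CH2Cl2, 0 °C
Reagents that add atoms: chlorotriethylsilane, CC[Si](Cl)(CC)CC
Why: Imidazole-mediated silylation of the primary alcohol is routine, leaves the epoxide intact and removes the free hydroxyl that could otherwise equilibrate the epoxide by Payne rearrangement under the basic conditions of step 2 and erode C10.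

Step 2
Reactants: 3 1,3-dithiane; 2 (R)-triethyl[(2-methyloxiran-2-yl)methoxy]silane
Product: 6 2-[(2R)-2-methyl-2,3-bis(triethylsilyloxy)propyl]-1,3-dithiane, via 2-lithio-1,3-dithiane 4 (not isolated), via tertiary lithium alkoxide 5 (not isolated)
Conditions: 3, n-BuLi, THF, −30 °C; 2, −30 → 0 °C; Et3SiOTf, −78 → 0 °C
Reagents that add atoms: triethylsilyl trifluoromethanesulfonate, CC[Si](CC)(CC)OS(=O)(=O)C(F)(F)F
Why: Corey–Seebach chemistry: 2-lithio-1,3-dithiane opens the 2,2-disubstituted epoxide at its unsubstituted carbon (SN2, forming C8–C9 without touching the C10 stereocentre), and the tertiary lithium alkoxide is silylated in the same flask by the silyl triflate, any oxygen-to-oxygen silyl shift converging on the same bis-silyl ether.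

Step 3
Reactants: 7 (S)-5-(hydroxymethyl)furan-2(5H)-one
Product: 8 (S)-5-[(tert-butyldiphenylsilyloxy)methyl]furan-2(5H)-one
Conditions: t-BuPh2SiCl, imidazole, CH2Cl2, 0 °C → rt
Reagents that add atoms: tert-butyl(chloro)diphenylsilane, CC(C)(C)[Si](Cl)(c1ccccc1)c1ccccc1
Why: Standard imidazole-mediated silylation of the primary alcohol, mild enough not to deprotonate the butenolide at C6, installs the bulky group that later shields one face of ring B.

Step 4
Reactants: 6 2-[(2R)-2-methyl-2,3-bis(triethylsilyloxy)propyl]-1,3-dithiane; 8 (S)-5-[(tert-butyldiphenylsilyloxy)methyl]furan-2(5H)-one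
Product: 11 Mannich lactone (3R,4S,5S)-5-[(tert-butyldiphenylsilyloxy)methyl]-3-[(dimethylamino)methyl]-4-{2-[(2R)-2-methyl-2,3-bis(triethylsilyloxy)propyl]-1,3-dithian-2-yl}dihydrofuran-2(3H)-one, via lithiated dithiane 9 (not isolated), via lithium lactone enolate 10 (not isolated)
Conditions: 6, t-BuLi, THF/HMPA (9:1), −78 °C; 8, −78 °C; [Me2N=CH2]I, −78 → 0 °C
Reagents that add atoms: N,N-dimethylmethyleneiminium iodide, C=[N+](C)C.[I-]
Why: Tandem Michael addition–Mannich capture: the 2-lithio-2-alkyl-1,3-dithiane (a Brook-stable O-silyl carbanion in THF/HMPA) adds 1,4 to the butenolide anti to the silyloxymethyl group, which sets C7 trans to C6, and the resulting lactone enolate is aminomethylated by the iminium salt anti to the new dithianyl group (C11, a stereocentre that is removed in step 10).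

Step 5
Reactants: 11 Mannich lactone with C1H2OSiEt3
Product: 13 aldehyde (3R,4S,5S)-5-[(tert-butyldiphenylsilyloxy)methyl]-3-[(dimethylamino)methyl]-4-{2-[(2R)-2-methyl-3-oxo-2-(triethylsilyloxy)propyl]-1,3-dithian-2-yl}dihydrofuran-2(3H)-one, via primary C1 alcohol 12 (not isolated)
Conditions: (COCl)2, DMSO, CH2Cl2, −78 → −40 °C; Et3N, −78 → 0 °C
Reagents that add atoms: none
Why: Swern oxidation applied directly to a primary triethylsilyl ether (oxidative desilylation) removes the less hindered silyl group through the hydrogen chloride formed on activation and oxidises the liberated alcohol, while the tertiary silyl ether, the tert-butyldiphenylsilyl ether, the dithiane and the amine survive, and the aldehyde, having no α-hydrogen, cannot epimerise at C10.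

Step 6
Reactants: 14 but-3-yn-1-ol
Product: 15 3-iodobut-3-en-1-ol
Conditions: Me3SiCl, NaI, H2O, MeCN, rt
Reagents that add atoms: sodium iodide, [Na+].[I-] (iodine delivered as hydrogen iodide formed in the flask)
Why: Markovnikov hydroiodination of the terminal alkyne by hydrogen iodide generated in situ places iodine on the internal carbon (future C4) and is done on the simplest substrate, so that no late alkyne chemistry is needed.

Step 7
Reactants: 15 3-iodobut-3-en-1-ol
Product: 16 5-[(3-iodobut-3-en-1-yl)sulfanyl]-1-phenyl-1H-tetrazole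
Conditions: 1-phenyl-1H-tetrazole-5-thiol, PPh3, diisopropyl azodicarboxylate, THF, 0 °C → rt
Reagents that add atoms: 1-phenyl-1H-tetrazole-5-thiol, Sc1nnnn1-c2ccccc2
Why: Mitsunobu thioetherification of a primary alcohol with the acidic heteroaryl thiol proceeds under neutral conditions that leave the iodoalkene untouched.

Step 8
Reactants: 16 5-[(3-iodobut-3-en-1-yl)sulfanyl]-1-phenyl-1H-tetrazole
Product: 17 5-[(3-iodobut-3-en-1-yl)sulfonyl]-1-phenyl-1H-tetrazole
Conditions: H2O2 (30%), (NH4)6Mo7O24·4H2O (cat.), EtOH, 0 °C → rt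
Reagents that add atoms: hydrogen peroxide, OO
Why: Molybdate-catalysed peroxide oxidation converts the sulfide to the sulfone, the electron-poor iodoalkene being far less reactive than sulfur toward the peroxomolybdate.

Step 9
Reactants: 13 C1 aldehyde; 17 5-[(3-iodobut-3-en-1-yl)sulfonyl]-1-phenyl-1H-tetrazole
Product: 19 diene (3R,4S,5S)-5-[(tert-butyldiphenylsilyloxy)methyl]-3-[(dimethylamino)methyl]-4-{2-[(2R,3E)-6-iodo-2-methyl-2-(triethylsilyloxy)hepta-3,6-dien-1-yl]-1,3-dithian-2-yl}dihydrofuran-2(3H)-one, via potassium sulfonyl carbanion 18 (not isolated)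
Conditions: 17, KN(SiMe3)2, DME, −60 °C; then 13, −60 °C → rt
Reagents that add atoms: none
Why: Julia–Kocienski olefination: the pre-formed potassium sulfonyl carbanion adds to the non-enolisable C1 aldehyde, Smiles rearrangement and loss of sulfur dioxide and the tetrazolone give the C1=C2 alkene, E-selectively for a 1-phenyltetrazolyl sulfone with a potassium counter-ion in DME and a branched aldehyde, and the weakly basic carbanion neither enolises the lactone nor attacks the iodoalkene at low temperature.

Step 10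
Reactants: 19 Mannich lactone diene
Product: 21 methylene lactone (4S,5S)-5-[(tert-butyldiphenylsilyloxy)methyl]-4-{2-[(2R,3E)-6-iodo-2-methyl-2-(triethylsilyloxy)hepta-3,6-dien-1-yl]-1,3-dithian-2-yl}-3-methylidenedihydrofuran-2(3H)-one, via trimethylammonium iodide 20 (not isolated)
Conditions: MeI, CH2Cl2, rt; then aq NaHCO3, EtOAc, rt
Reagents that add atoms: none
Why: Quaternisation of the Mannich base followed by mild base-induced β-elimination of trimethylamine is the classical unmasking of an α-methylene lactone, and without water or heat methyl iodide alkylates the amine much faster than the dithiane sulfur.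

Step 11
Reactants: 21 methylene lactone dithiane
Product: 22 ketone (4S,5S)-5-[(tert-butyldiphenylsilyloxy)methyl]-4-[(3R,4E)-7-iodo-3-methyl-3-(triethylsilyloxy)octa-4,7-dienoyl]-3-methylidenedihydrofuran-2(3H)-one
Conditions: PhI(OCOCF3)2, MeCN/H2O (9:1), 0 °C, short reaction time, pH 7 buffer work-up
Reagents that add atoms: water, O
Why: Oxidative dithiane hydrolysis with the hypervalent iodine reagent is complete within minutes at 0 °C, tolerates alkenes, the iodoalkene, silyl ethers and the methylene lactone, and its non-basic medium keeps the β,γ-unsaturated keto lactone from isomerising into conjugation or epimerising at C7.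

Step 12
Reactants: 22 C8 ketone
Product: 23 alcohol (4R,5S)-5-[(tert-butyldiphenylsilyloxy)methyl]-4-[(1R,3R,4E)-1-hydroxy-7-iodo-3-methyl-3-(triethylsilyloxy)octa-4,7-dien-1-yl]-3-methylidenedihydrofuran-2(3H)-one
Conditions: (S)-1-methyl-3,3-diphenyltetrahydro-1H,3H-pyrrolo[1,2-c][1,3,2]oxazaborole (1 equiv), catecholborane, toluene, −78 °C
Reagents that add atoms: none
Why: Corey–Bakshi–Shibata reduction sets C8 under reagent control, since the ketone binds the (S)-oxazaborolidine with the branched C7 side as the large and the C9 methylene as the small substituent, so hydride reaches the face that gives 8R (the sense of acetophenone to (R)-1-phenylethanol), and catecholborane at −78 °C reduces neither the alkenes nor the methylene lactone.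

Step 13
Reactants: 23 C8 alcohol
Product: 24 tiglate (1R,3R,4E)-1-{(2S,3R)-2-[(tert-butyldiphenylsilyloxy)methyl]-4-methylidene-5-oxotetrahydrofuran-3-yl}-7-iodo-3-methyl-3-(triethylsilyloxy)octa-4,7-dien-1-yl (2E)-2-methylbut-2-enoate
Conditions: tiglic acid, 2,4,6-trichlorobenzoyl chloride, Et3N, toluene, rt; then 23, 4-(dimethylamino)pyridine, rt
Reagents that add atoms: tiglic acid [(2E)-2-methylbut-2-enoic acid], C/C=C(\C)C(=O)O
Why: Yamaguchi esterification acylates the hindered secondary C8 alcohol through the mixed anhydride and the acylpyridinium ion faster than the alcohol can translactonise, leaves the tertiary silyl ether untouched, and cannot scramble the acid geometry because the tiglate is the stable E isomer.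

Step 14
Reactants: 24 bis-silylated tiglate
Product: 25 diol (1R,3R,4E)-3-hydroxy-1-[(2S,3R)-2-(hydroxymethyl)-4-methylidene-5-oxotetrahydrofuran-3-yl]-7-iodo-3-methylocta-4,7-dien-1-yl (2E)-2-methylbut-2-enoate
Conditions: HF·pyridine, pyridine, THF, 0 °C → rt
Reagents that add atoms: none
Why: Buffered hydrogen fluoride removes the tertiary triethylsilyl and the primary tert-butyldiphenylsilyl ether without touching the esters, ring B or the iodoalkene, and avoids basic fluoride that could add to the methylene lactone.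

Step 15
Reactants: 25 diol
Product: 26 iodoalkenyl aldehyde (1R,3R,4E)-1-[(2S,3R)-2-formyl-4-methylidene-5-oxotetrahydrofuran-3-yl]-3-hydroxy-7-iodo-3-methylocta-4,7-dien-1-yl (2E)-2-methylbut-2-enoate
Conditions: Dess–Martin periodinane (1,1,1-triacetoxy-1,1-dihydro-1,2-benziodoxol-3(1H)-one), CH2Cl2, 0 °C → rt; used crude
Reagents that add atoms: none
Why: Dess–Martin oxidation converts the primary C5 alcohol to the aldehyde under near-neutral conditions, the tertiary allylic alcohol being unreactive, and the α-oxygenated aldehyde is used at once to avoid epimerisation at C6.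

Step 16
Reactants: 26 iodoalkenyl aldehyde
Product: 27 macrocyclic alcohol (3aR,4R,6R,7E,11S,11aS)-6,11-dihydroxy-6-methyl-3,10-dimethylidene-2-oxo-2,3,3a,4,5,6,9,10,11,11a-decahydrocyclodeca[b]furan-4-yl (2E)-2-methylbut-2-enoate (5-O-deacetyl target)
Conditions: CrCl2 (large excess), NiCl2 (cat.), degassed DMSO, rt, slow addition of 26 to a final concentration of about 2 mM
Reagents that add atoms: none
Why: Zerovalent nickel, formed from NiCl2 by CrCl2, inserts into the C4–I bond, the alkenyl group passes to trivalent chromium and the alkenylchromium adds to the C5 aldehyde, which is the Nozaki–Hiyama–Kishi macrocyclisation of an iodoalkenyl aldehyde, well known for medium-ring allylic alcohols. Ring A closes at C4–C5 in a 10-exo-trig mode and the C4=C15 methylene stays exocyclic. The trans-fused ring B, the E-C1=C2 alkene and the fully substituted C10 fold the chain toward closure, and high dilution suppresses intermolecular coupling. The new stereocentre C5 is controlled by C6: the forming bond must lie gauche to C6–C7 and is best placed antiperiplanar to the C6–O bond, and the tether from C7 draws C4 to the C7 side of the carbonyl, which turns the chromium-bound oxygen anti to C7 and away from the C8 tiglate, so that the Si face is attacked and the required 5S (5,6-syn) carbinol should result. The needed chemoselectivity for the aldehyde over the tiglate, the lactone and the free tertiary alcohol is inherent in the weakly basic alkenylchromium reagent.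

Step 17
Reactants: 27 macrocyclic alcohol
Product: 28 target (3aR,4R,6R,7E,11S,11aS)-11-acetoxy-6-hydroxy-6-methyl-3,10-dimethylidene-2-oxo-2,3,3a,4,5,6,9,10,11,11a-decahydrocyclodeca[b]furan-4-yl (2E)-2-methylbut-2-enoate
Conditions: Ac2O, pyridine, 4-(dimethylamino)pyridine (cat.), CH2Cl2, 0 °C
Reagents that add atoms: acetic anhydride, CC(=O)OC(C)=O
Why: Acetylation with acetic anhydride and the nucleophilic pyridine catalyst takes place at the secondary allylic C5 hydroxyl only, the tertiary C10 hydroxyl being inert under these conditions, and touches no stereocentre.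

**Compound list**

1 | (S)-2-methylglycidol | C[C@]1(CO)CO1 | starting material
2 | (R)-triethyl[(2-methyloxiran-2-yl)methoxy]silane (same spatial arrangement as 1) | C[C@]1(CO[Si](CC)(CC)CC)CO1 | intermediate
3 | 1,3-dithiane | C1CSCSC1 | starting material
4 | 2-lithio-1,3-dithiane | [Li]C1SCCCS1 | intermediate (not isolated)
5 | lithium (2R)-1-(1,3-dithian-2-yl)-2-methyl-3-(triethylsilyloxy)propan-2-olate | C[C@](O[Li])(CO[Si](CC)(CC)CC)CC1SCCCS1 | intermediate (not isolated)
6 | 2-[(2R)-2-methyl-2,3-bis(triethylsilyloxy)propyl]-1,3-dithiane (C8, C9, C10, C1 unit) | C[C@](O[Si](CC)(CC)CC)(CO[Si](CC)(CC)CC)CC1SCCCS1 | intermediate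
7 | (S)-5-(hydroxymethyl)furan-2(5H)-one | OC[C@H]1OC(=O)C=C1 | starting material
8 | (S)-5-[(tert-butyldiphenylsilyloxy)methyl]furan-2(5H)-one | CC(C)(C)[Si](OC[C@H]1OC(=O)C=C1)(c2ccccc2)c3ccccc3 | intermediate
9 | 2-lithio-2-[(2R)-2-methyl-2,3-bis(triethylsilyloxy)propyl]-1,3-dithiane | C[C@](O[Si](CC)(CC)CC)(CO[Si](CC)(CC)CC)CC1([Li])SCCCS1 | intermediate (not isolated)
10 | lithium (4S,5S)-5-[(tert-butyldiphenylsilyloxy)methyl]-4-{2-[(2R)-2-methyl-2,3-bis(triethylsilyloxy)propyl]-1,3-dithian-2-yl}-4,5-dihydrofuran-2-olate | [Li]OC1=C[C@H](C2(C[C@@](C)(O[Si](CC)(CC)CC)CO[Si](CC)(CC)CC)SCCCS2)[C@@H](CO[Si](c3ccccc3)(c4ccccc4)C(C)(C)C)O1 | intermediate (not isolated)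
11 | (3R,4S,5S)-5-[(tert-butyldiphenylsilyloxy)methyl]-3-[(dimethylamino)methyl]-4-{2-[(2R)-2-methyl-2,3-bis(triethylsilyloxy)propyl]-1,3-dithian-2-yl}dihydrofuran-2(3H)-one (all-trans lactone) | CC(C)(C)[Si](OC[C@H]1OC(=O)[C@@H](CN(C)C)[C@@H]1C2(C[C@@](C)(O[Si](CC)(CC)CC)CO[Si](CC)(CC)CC)SCCCS2)(c3ccccc3)c4ccccc4 | intermediate
12 | (3R,4S,5S)-5-[(tert-butyldiphenylsilyloxy)methyl]-3-[(dimethylamino)methyl]-4-{2-[(2R)-3-hydroxy-2-methyl-2-(triethylsilyloxy)propyl]-1,3-dithian-2-yl}dihydrofuran-2(3H)-one | CC(C)(C)[Si](OC[C@H]1OC(=O)[C@@H](CN(C)C)[C@@H]1C2(C[C@@](C)(O[Si](CC)(CC)CC)CO)SCCCS2)(c3ccccc3)c4ccccc4 | intermediate (not isolated)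
13 | (3R,4S,5S)-5-[(tert-butyldiphenylsilyloxy)methyl]-3-[(dimethylamino)methyl]-4-{2-[(2R)-2-methyl-3-oxo-2-(triethylsilyloxy)propyl]-1,3-dithian-2-yl}dihydrofuran-2(3H)-one (C1 aldehyde) | CC(C)(C)[Si](OC[C@H]1OC(=O)[C@@H](CN(C)C)[C@@H]1C2(C[C@@](C)(O[Si](CC)(CC)CC)C=O)SCCCS2)(c3ccccc3)c4ccccc4 | intermediate
14 | but-3-yn-1-ol | C#CCCO | starting material
15 | 3-iodobut-3-en-1-ol | C=C(I)CCO | intermediate
16 | 5-[(3-iodobut-3-en-1-yl)sulfanyl]-1-phenyl-1H-tetrazole | C=C(I)CCSc1nnnn1-c2ccccc2 | intermediate
17 | 5-[(3-iodobut-3-en-1-yl)sulfonyl]-1-phenyl-1H-tetrazole | C=C(I)CCS(=O)(=O)c1nnnn1-c2ccccc2 | intermediate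
18 | potassium α-sulfonyl carbanion of 17 | [K]C(CC(I)=C)S(=O)(=O)c1nnnn1-c2ccccc2 | intermediate (not isolated)
19 | (3R,4S,5S)-5-[(tert-butyldiphenylsilyloxy)methyl]-3-[(dimethylamino)methyl]-4-{2-[(2R,3E)-6-iodo-2-methyl-2-(triethylsilyloxy)hepta-3,6-dien-1-yl]-1,3-dithian-2-yl}dihydrofuran-2(3H)-one | CC(C)(C)[Si](OC[C@H]1OC(=O)[C@@H](CN(C)C)[C@@H]1C2(C[C@@](C)(O[Si](CC)(CC)CC)/C=C/CC(I)=C)SCCCS2)(c3ccccc3)c4ccccc4 | intermediate
20 | trimethylammonium iodide of 19 (N-methylated at the C13 amine) | CC(C)(C)[Si](OC[C@H]1OC(=O)[C@@H](C[N+](C)(C)C)[C@@H]1C2(C[C@@](C)(O[Si](CC)(CC)CC)/C=C/CC(I)=C)SCCCS2)(c3ccccc3)c4ccccc4.[I-] | intermediate (not isolated)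
21 | (4S,5S)-5-[(tert-butyldiphenylsilyloxy)methyl]-4-{2-[(2R,3E)-6-iodo-2-methyl-2-(triethylsilyloxy)hepta-3,6-dien-1-yl]-1,3-dithian-2-yl}-3-methylidenedihydrofuran-2(3H)-one | CC(C)(C)[Si](OC[C@H]1OC(=O)C(=C)[C@@H]1C2(C[C@@](C)(O[Si](CC)(CC)CC)/C=C/CC(I)=C)SCCCS2)(c3ccccc3)c4ccccc4 | intermediate
22 | (4S,5S)-5-[(tert-butyldiphenylsilyloxy)methyl]-4-[(3R,4E)-7-iodo-3-methyl-3-(triethylsilyloxy)octa-4,7-dienoyl]-3-methylidenedihydrofuran-2(3H)-one (C8 ketone) | CC(C)(C)[Si](OC[C@H]1OC(=O)C(=C)[C@@H]1C(=O)C[C@@](C)(O[Si](CC)(CC)CC)/C=C/CC(I)=C)(c2ccccc2)c3ccccc3 | intermediate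
23 | (4R,5S)-5-[(tert-butyldiphenylsilyloxy)methyl]-4-[(1R,3R,4E)-1-hydroxy-7-iodo-3-methyl-3-(triethylsilyloxy)octa-4,7-dien-1-yl]-3-methylidenedihydrofuran-2(3H)-one (8R alcohol) | CC(C)(C)[Si](OC[C@H]1OC(=O)C(=C)[C@@H]1[C@H](O)C[C@@](C)(O[Si](CC)(CC)CC)/C=C/CC(I)=C)(c2ccccc2)c3ccccc3 | intermediate
24 | (1R,3R,4E)-1-{(2S,3R)-2-[(tert-butyldiphenylsilyloxy)methyl]-4-methylidene-5-oxotetrahydrofuran-3-yl}-7-iodo-3-methyl-3-(triethylsilyloxy)octa-4,7-dien-1-yl (2E)-2-methylbut-2-enoate | CC(C)(C)[Si](OC[C@H]1OC(=O)C(=C)[C@@H]1[C@H](OC(=O)/C(C)=C/C)C[C@@](C)(O[Si](CC)(CC)CC)/C=C/CC(I)=C)(c2ccccc2)c3ccccc3 | intermediate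
25 | (1R,3R,4E)-3-hydroxy-1-[(2S,3R)-2-(hydroxymethyl)-4-methylidene-5-oxotetrahydrofuran-3-yl]-7-iodo-3-methylocta-4,7-dien-1-yl (2E)-2-methylbut-2-enoate | OC[C@H]1OC(=O)C(=C)[C@@H]1[C@H](OC(=O)/C(C)=C/C)C[C@@](C)(O)/C=C/CC(I)=C | intermediate
26 | (1R,3R,4E)-1-[(2S,3R)-2-formyl-4-methylidene-5-oxotetrahydrofuran-3-yl]-3-hydroxy-7-iodo-3-methylocta-4,7-dien-1-yl (2E)-2-methylbut-2-enoate (precursor of the key step) | O=C[C@H]1OC(=O)C(=C)[C@@H]1[C@H](OC(=O)/C(C)=C/C)C[C@@](C)(O)/C=C/CC(I)=C | intermediate
27 | (3aR,4R,6R,7E,11S,11aS)-6,11-dihydroxy-6-methyl-3,10-dimethylidene-2-oxo-2,3,3a,4,5,6,9,10,11,11a-decahydrocyclodeca[b]furan-4-yl (2E)-2-methylbut-2-enoate (product of the key step; 5S,6S,7R,8R,10R in the ring A numbering) | C=C1C(=O)O[C@H]2[C@H]1[C@H](OC(=O)/C(C)=C/C)C[C@@](C)(O)/C=C/CC(=C)[C@@H]2O | intermediate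
28 | (3aR,4R,6R,7E,11S,11aS)-11-acetoxy-6-hydroxy-6-methyl-3,10-dimethylidene-2-oxo-2,3,3a,4,5,6,9,10,11,11a-decahydrocyclodeca[b]furan-4-yl (2E)-2-methylbut-2-enoate | C=C1C(=O)O[C@H]2[C@H]1[C@H](OC(=O)/C(C)=C/C)C[C@@](C)(O)/C=C/CC(=C)[C@@H]2OC(C)=O | target

**Count and risks**

Total step count: 17. Longest linear sequence: 13 steps (1 → 2 → 6 → 11 → 13 → 19 → 21 → 22 → 23 → 24 → 25 → 26 → 27 → 28, that is steps 1, 2, 4, 5 and 9 to 17).

The three steps most likely to fail:

Step 16 (ring closure). The danger is poor facial selectivity at the C5 aldehyde, the alkenylchromium adding mainly to the Re face, alongside some intermolecular coupling. The fallback corrects the stereocentre by inversion instead of relying on the direct addition. It sets out from aldehyde 26, which is cyclised as before, and the 5R carbinol, the 5-epi macrocyclic alcohol F1, is collected. Mitsunobu esterification of F1 with acetic acid (PPh3, diisopropyl azodicarboxylate, toluene, 0 °C; betaine pre-formed so that the phosphine does not add to the methylene lactone) displaces the activated secondary allylic oxygen with inversion. The tertiary C10 hydroxyl does not take part, and the fallback comes back to the route at target 28, so that step 17 is not needed for this material.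

Step 12 (C8 reduction). The danger is poor facial selectivity if the inherent bias of the C7-branched ketone opposes the (S)-oxazaborolidine, and to a lesser degree 1,4-reduction of the methylene lactone. The fallback uses the substrate bias instead of opposing it. It sets out from ketone 22, which is reduced with (R)-1-methyl-3,3-diphenyltetrahydro-1H,3H-pyrrolo[1,2-c][1,3,2]oxazaborole and catecholborane, then the matched pair, to the 8S alcohol F2. Mitsunobu esterification of F2 with tiglic acid (PPh3, diisopropyl azodicarboxylate, THF) installs the ester with inversion at C8 and comes back to the route at tiglate 24, replacing step 13.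

Step 4 (tandem addition and capture). The danger is incomplete capture of the crowded lactone enolate, which sits next to the fully substituted dithiane carbon, so that proton transfer outruns aminomethylation. The fallback separates the two bond formations. It sets out from dithiane 6 and butenolide 8: the lithiated dithiane is added as before, but the enolate is quenched with aqueous NH4Cl to give the trans-disubstituted lactone F3. F3 is then enolised on its own with LiN(i-Pr)2 in THF at −78 °C, where the lactone α-position is the only acidic site, and treated with [Me2N=CH2]I, which comes back to the route at Mannich lactone 11.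

**Further compounds**

F1 | step 16 | (3aR,4R,6R,7E,11R,11aS)-6,11-dihydroxy-6-methyl-3,10-dimethylidene-2-oxo-2,3,3a,4,5,6,9,10,11,11a-decahydrocyclodeca[b]furan-4-yl (2E)-2-methylbut-2-enoate (5-epi-27) | C=C1C(=O)O[C@H]2[C@H]1[C@H](OC(=O)/C(C)=C/C)C[C@@](C)(O)/C=C/CC(=C)[C@H]2O
F2 | step 12 | (4R,5S)-5-[(tert-butyldiphenylsilyloxy)methyl]-4-[(1S,3R,4E)-1-hydroxy-7-iodo-3-methyl-3-(triethylsilyloxy)octa-4,7-dien-1-yl]-3-methylidenedihydrofuran-2(3H)-one (8-epi-23) | CC(C)(C)[Si](OC[C@H]1OC(=O)C(=C)[C@@H]1[C@@H](O)C[C@@](C)(O[Si](CC)(CC)CC)/C=C/CC(I)=C)(c2ccccc2)c3ccccc3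
F3 | step 4 | (4S,5S)-5-[(tert-butyldiphenylsilyloxy)methyl]-4-{2-[(2R)-2-methyl-2,3-bis(triethylsilyloxy)propyl]-1,3-dithian-2-yl}dihydrofuran-2(3H)-one | CC(C)(C)[Si](OC[C@H]1OC(=O)C[C@@H]1C2(C[C@@](C)(O[Si](CC)(CC)CC)CO[Si](CC)(CC)CC)SCCCS2)(c3ccccc3)c4ccccc4
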